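**Retrosynthetic overview**
- Feature: in each 2,4,7-trimethyl-octahydrocyclopenta[c]pyridine unit, ring-fusion carbon C4a carries the C4(Me)–C3–N2 chain and lies β to C1. With C1 drawn as an aryl ketone on C6 or C8 of flavan ring A, C4–C4a is the bond a propanamide α-carbanion makes by 1,4-addition to a 1-aroylcyclopentene.
- Disconnections, target backwards: 2 × C1–N2 (benzylic C–N, lactam closure, with C3 as carbonyl); 2 × C4–C4a (Michael union with N-methylpropanamide); 2 × aryl–C1 (addition of the ring A aryllithiums of penta-O-benzylcatechin, one position at a time, to (5S)-5-methylcyclopent-1-ene-1-carbaldehyde, then oxidation).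
- Ring order: rings A, B and C of the chroman come with (+)-catechin; the two cyclopentanes come from (S)-pulegone by Favorskii ring contraction; the two piperidine rings are closed last, as N-methyl lactams, and then reduced.

Key step: step 13

Remark: C4 of each alkaloid unit is not controlled in the Michael union; it is carried as an epimer mixture (drawn without a descriptor) through steps 13 to 15 and set by base equilibration in step 16. The single bromine–lithium exchange of step 10 is not expected to distinguish C6 from C8; compound 15 is drawn as the 6-bromo-8-carbinol isomer, its 8-bromo-6-carbinol isomer is carried along, and both give 17. All equivalents are proposals.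

**Step 1**
Reactants: 1 (S)-(−)-pulegone
Product: 3 methyl pulegenate [methyl (2S)-2-methyl-5-(propan-2-ylidene)cyclopentane-1-carboxylate; C1 epimers], via pulegone dibromide 2 (not isolated)
Conditions: Br2, NaHCO3, Et2O, −10 °C; then NaOMe, MeOH, reflux
Reagents that add atoms: sodium methoxide, C[O-].[Na+]
Why: Bromine adds to the electron-rich isopropylidene double bond and methoxide then drives a Favorskii ring contraction of dibromide 2 (C6 enolate, cyclopropanone, methanolysis and loss of the second bromide to restore the isopropylidene group), a sequence that never touches the methyl-bearing stereocentre, which is β to the carbonyl group.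

**Step 2**
Reactants: 3 methyl pulegenate
Product: 4 methyl (2S)-2-methyl-5-oxocyclopentane-1-carboxylate
Conditions: O3, CH2Cl2–MeOH, −78 °C; then Me2S, −78 °C → rt
Reagents that add atoms: ozone, [O-][O+]=O
Why: Ozonolysis with reductive work-up cleaves the only C=C bond, a tetrasubstituted exocyclic alkene, to the ring ketone and acetone, and the methyl-bearing centre is not α to either carbonyl group and so keeps its configuration.

**Step 3**
Reactants: 4 methyl (2S)-2-methyl-5-oxocyclopentane-1-carboxylate
Product: 5 methyl (5S)-2-hydroxy-5-methylcyclopentane-1-carboxylate (diastereomer mixture at C1 and C2)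
Conditions: NaBH4, MeOH, 0 °C
Reagents that add atoms: none
Why: Borohydride reduction takes the ketone of the β-keto ester and leaves the ester; the new carbinol centre and the epimerisable C1 are formed as mixtures, which is harmless because both carbons become sp2 in step 4.

**Step 4**
Reactants: 5 methyl (5S)-2-hydroxy-5-methylcyclopentane-1-carboxylate
Product: 7 methyl (5S)-5-methylcyclopent-1-ene-1-carboxylate, via mesylate 6 (not isolated)
Conditions: MsCl, Et3N, CH2Cl2, 0 °C; then DBU, rt → 40 °C
Reagents that add atoms: none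
Why: Mesylation followed by DBU-induced E1cB elimination through the ester enolate gives the conjugated cyclopentene ester from every diastereomer of 5, and the C5 methine is not acidic (its anion would be cross-conjugated), so the stereocentre is retained.

**Step 5**
Reactants: 7 methyl (5S)-5-methylcyclopent-1-ene-1-carboxylate
Product: 8 [(5S)-5-methylcyclopent-1-en-1-yl]methanol
Conditions: i-Bu2AlH (2.2 equiv), CH2Cl2, −78 → 0 °C; then aq potassium sodium tartrate
Reagents that add atoms: none
Why: Two equivalents of i-Bu2AlH reduce the conjugated ester by 1,2-hydride addition to the allylic alcohol (ester reduction) and leave the trisubstituted alkene and the non-acidic C5 stereocentre untouched.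

**Step 6**
Reactants: 8 [(5S)-5-methylcyclopent-1-en-1-yl]methanol
Product: 9 (5S)-5-methylcyclopent-1-ene-1-carbaldehyde
Conditions: MnO2 (10 equiv), CH2Cl2, rt
Reagents that add atoms: none
Why: MnO2 oxidises allylic alcohols to enals under neutral heterogeneous conditions (allylic alcohol oxidation), so neither double-bond migration nor loss of the C5 configuration is expected, and the volatile aldehyde can be carried on as a filtered solution.

**Step 7**
Reactants: 10 (+)-catechin
Product: 11 5,7,3',4'-tetra-O-benzylcatechin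
Conditions: BnBr (4.4 equiv), K2CO3, DMF, 0 °C → rt
Reagents that add atoms: benzyl bromide, BrCc1ccccc1
Why: Williamson etherification under carbonate base benzylates the four phenols (much more acidic than the C3 alcohol) and leaves the secondary hydroxyl group and both stereocentres of ring C untouched.

**Step 8**
Reactants: 11 5,7,3',4'-tetra-O-benzylcatechin
Product: 12 penta-O-benzylcatechin
Conditions: NaH, BnBr, Bu4NI (cat.), DMF, 0 °C → rt
Reagents that add atoms: benzyl bromide, BrCc1ccccc1
Why: With the phenols capped, sodium hydride forms the C3 alkoxide, which is benzylated in a second Williamson etherification; no ring opening at C2 is possible once the phenols are ethers.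

**Step 9**
Reactants: 12 penta-O-benzylcatechin
Product: 13 6,8-dibromo-penta-O-benzylcatechin
Conditions: NBS (2.1 equiv), CH2Cl2, 0 °C → rt
Reagents that add atoms: N-bromosuccinimide, O=C1CCC(=O)N1Br
Why: Electrophilic aromatic bromination occurs at C6 and C8 of ring A, the only positions flanked by two oxygen substituents, well before the less activated dialkoxyphenyl ring B reacts.

**Step 10**
Reactants: 13 6,8-dibromo-penta-O-benzylcatechin; 9 (5S)-5-methylcyclopent-1-ene-1-carbaldehyde
Product: 15 6-bromo-8-{hydroxy[(5S)-5-methylcyclopent-1-en-1-yl]methyl}-penta-O-benzylcatechin (carbinol epimers; drawn regioisomer), via 6-bromo-8-lithio arene 14 (not isolated)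
Conditions: n-BuLi (1.05 equiv), THF, −78 °C; then 9 (1.2 equiv), −78 → −40 °C; then H2O
Reagents that add atoms: none
Why: One equivalent of n-BuLi exchanges a single bromine (bromine–lithium exchange; a second exchange on the aryllithium is far slower and any dilithio arene comproportionates with 13), and the aryllithium flanked by two alkoxy groups adds 1,2 to the unhindered enal to give the allylic benzylic carbinol, whose configuration and ring position (C6 or C8) are immaterial because step 11 fills the other position and step 12 removes the carbinol centres.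

**Step 11**
Reactants: 15 6-bromo-8-{hydroxy[(5S)-5-methylcyclopent-1-en-1-yl]methyl}-penta-O-benzylcatechin; 9 (5S)-5-methylcyclopent-1-ene-1-carbaldehyde
Product: 17 6,8-bis{hydroxy[(5S)-5-methylcyclopent-1-en-1-yl]methyl}-penta-O-benzylcatechin (carbinol epimers), via lithium alkoxide aryllithium 16 (not isolated)
Conditions: t-BuLi (3.2 equiv), THF, −78 °C; then 9 (1.5 equiv), −78 → −40 °C; then H2O
Reagents that add atoms: none
Why: The first equivalent of t-BuLi turns the hydroxyl group into its lithium alkoxide, two more effect the remaining bromine–lithium exchange irreversibly, and aryllithium 16 adds 1,2 to a second molecule of enal 9 (organolithium addition to an aldehyde), the alkoxide keeping the first carbinol inert during the step.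

**Step 12**
Reactants: 17 6,8-bis{hydroxy[(5S)-5-methylcyclopent-1-en-1-yl]methyl}-penta-O-benzylcatechin
Product: 18 6,8-bis{[(5S)-5-methylcyclopent-1-en-1-yl]carbonyl}-penta-O-benzylcatechin
Conditions: Dess–Martin periodinane (2.6 equiv), pyridine, CH2Cl2, 0 °C → rt
Reagents that add atoms: none
Why: Dess–Martin oxidation converts both secondary allylic benzylic carbinols into the aryl enones under buffered conditions that should not ionise the electron-rich benzylic positions, and the methyl-bearing stereocentres are not enolisable because their anion would be cross-conjugated.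

**Step 13**
Reactants: 18 6,8-bis{[(5S)-5-methylcyclopent-1-en-1-yl]carbonyl}-penta-O-benzylcatechin; 19 N-methylpropanamide
Product: 22 6,8-bis{[(1R,2S,5S)-5-methyl-2-(1-(methylamino)-1-oxopropan-2-yl)cyclopentyl]carbonyl}-penta-O-benzylcatechin (epimers at the amide α-carbon C4), via amide dianion 20 (not isolated), via tetralithium bis(enolate) adduct 21 (not isolated)
Conditions: 19 (6 equiv), n-BuLi (12 equiv), THF, 0 °C; then 18, −78 → −40 °C; 2,6-di-tert-butylphenol, THF, −78 °C; then AcOH
Reagents that add atoms: none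
Why: The carbon terminus of dianion 20 attacks the ring β-carbon (C4a) of each enone because both faces of the carbonyl carbon are screened by the two ortho benzyloxy groups of the twisted aryl ketone, just as 1,2-addition is suppressed in mesityl-type ketones; the closest known reaction type is the Michael addition of amide enolates and secondary-amide dianions to hindered aryl enones. No ring is closed in this step; two C4–C4a bonds are formed and the adducts persist as the lithium enolates 21 until the quench. At C4a the nucleophile should enter anti to the C7 methyl group, which is held pseudoaxial by A(1,2) strain against the aroyl group and so covers one face of the cyclopentene. At C7a the bulky phenol should deliver the proton to the enolate face opposite the new, larger C4a arm, which leaves the aroyl group cis to that arm and trans to the methyl group (kinetic control, cold quench, no later exposure to base). C4 is not controlled and is corrected in step 16. The step needs 1,4-addition to win over 1,2-addition and over γ-deprotonation at the ring CH2, which the di-ortho-substituted ketone, the low temperature and the excess of carbon nucleophile are meant to secure.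

**Step 14**
Reactants: 22 bis(δ-keto N-methylamide)
Product: 23 bis(benzylic carbinol) of 22 (carbinol and C4 epimers)
Conditions: LiBH4, THF, 0 °C → rt
Reagents that add atoms: none
Why: Borohydride reduction of the aryl ketones to the benzylic carbinols proceeds without touching the secondary amides or the benzyl ethers under conditions too weakly basic to epimerise C7a, and the configuration of the new carbinol centres is irrelevant because they are ionised in step 15.

**Step 15**
Reactants: 23 bis(benzylic carbinol)
Product: 24 6,8-bis[(1R,4aS,7S,7aR)-2,4,7-trimethyl-3-oxooctahydro-1H-cyclopenta[c]pyridin-1-yl]-penta-O-benzylcatechin (C4 epimers)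
Conditions: TFA (10 equiv), CH2Cl2, 0 °C → rt
Reagents that add atoms: none
Why: Acid ionises each 2,4,6-trioxygenated benzylic carbinol to a stabilised cation that is captured by the amide nitrogen in a six-membered ring (intramolecular amidoalkylation, SN1), and because the benzylic C1–N bond of such a lactam re-ionises under the same acid the C1 centres should settle to the more stable isomer, aryl pseudoaxial and trans to the C7a–C7 bond, which avoids A(1,3) strain with N-methyl and is the target configuration.

**Step 16**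
Reactants: 24 bis-lactam (C4 epimers)
Product: 25 6,8-bis[(1R,4R,4aS,7S,7aR)-2,4,7-trimethyl-3-oxooctahydro-1H-cyclopenta[c]pyridin-1-yl]-penta-O-benzylcatechin
Conditions: t-BuOK (0.5 equiv), t-BuOH–THF, 50 °C
Reagents that add atoms: none
Why: Reversible enolisation of the lactams with t-BuOK equilibrates only C4 (the sole acidic CH), and the epimer with the C4 methyl pseudoequatorial and trans to the C4a–C5 bond, on the convex face of the cis-fused bicycle and clear of the cyclopentane C5 methylene, should dominate (thermodynamic epimerisation α to a carbonyl group).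

**Step 17**
Reactants: 25 bis-lactam (4R isomers)
Product: 26 6,8-bis[(1R,4R,4aR,7S,7aR)-2,4,7-trimethyloctahydro-1H-cyclopenta[c]pyridin-1-yl]-penta-O-benzylcatechin
Conditions: AlH3 (from LiAlH4 and AlCl3, 3:1), THF, 0 °C → rt
Reagents that add atoms: none
Why: Alane reduces tertiary lactams cleanly to amines through the C3 iminium ion (amide reduction) and leaves benzyl ethers, the benzylic C1–N bonds and all stereocentres unchanged.

**Step 18**
Reactants: 26 bis-amine pentabenzyl ether
Product: 27 (2R,3S)-2-(3,4-dihydroxyphenyl)-6,8-bis[(1R,4R,4aR,7S,7aR)-2,4,7-trimethyloctahydro-1H-cyclopenta[c]pyridin-1-yl]chromane-3,5,7-triol (target)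
Conditions: H2 (1 atm), Pd/C (10%), EtOAc–MeOH, rt
Reagents that add atoms: none
Why: Catalytic hydrogenolysis removes the five O-benzyl groups under neutral conditions at ambient pressure, where cleavage of benzyl ethers is much faster than cleavage of the hindered ring C1–N and C2–O1 bonds.

**Compound list**
1 | (S)-(−)-pulegone [(5S)-5-methyl-2-(propan-2-ylidene)cyclohexan-1-one] | C[C@H]1CCC(=C(C)C)C(=O)C1 | starting material
2 | pulegone dibromide [(5S)-2-bromo-2-(2-bromopropan-2-yl)-5-methylcyclohexan-1-one, C2 epimers] | C[C@H]1CCC(Br)(C(C)(C)Br)C(=O)C1 | intermediate (not isolated)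
3 | methyl pulegenate [methyl (2S)-2-methyl-5-(propan-2-ylidene)cyclopentane-1-carboxylate, C1 epimers] | C[C@H]1CCC(=C(C)C)C1C(=O)OC | intermediate
4 | methyl (2S)-2-methyl-5-oxocyclopentane-1-carboxylate | C[C@H]1CCC(=O)C1C(=O)OC | intermediate
5 | methyl (5S)-2-hydroxy-5-methylcyclopentane-1-carboxylate (mixture at C1, C2) | C[C@H]1CCC(O)C1C(=O)OC | intermediate
6 | methyl (5S)-2-(methanesulfonyloxy)-5-methylcyclopentane-1-carboxylate | C[C@H]1CCC(OS(C)(=O)=O)C1C(=O)OC | intermediate (not isolated)
7 | methyl (5S)-5-methylcyclopent-1-ene-1-carboxylate | C[C@H]1CCC=C1C(=O)OC | intermediate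
8 | [(5S)-5-methylcyclopent-1-en-1-yl]methanol | C[C@H]1CCC=C1CO | intermediate
9 | (5S)-5-methylcyclopent-1-ene-1-carbaldehyde | C[C@H]1CCC=C1C=O | intermediate
10 | (+)-catechin [(2R,3S)-2-(3,4-dihydroxyphenyl)chromane-3,5,7-triol] | Oc1cc(O)c2c(c1)O[C@H](c1ccc(O)c(O)c1)[C@@H](O)C2 | starting material
11 | 5,7,3',4'-tetra-O-benzylcatechin [(2R,3S)-5,7-bis(benzyloxy)-2-[3,4-bis(benzyloxy)phenyl]chroman-3-ol] | C(c1ccccc1)Oc1cc(OCc3ccccc3)c2c(c1)O[C@H](c1ccc(OCc3ccccc3)c(OCc3ccccc3)c1)[C@@H](O)C2 | intermediate
12 | penta-O-benzylcatechin [(2R,3S)-3,5,7-tris(benzyloxy)-2-[3,4-bis(benzyloxy)phenyl]chromane] | C(c1ccccc1)Oc1cc(OCc3ccccc3)c2c(c1)O[C@H](c1ccc(OCc3ccccc3)c(OCc3ccccc3)c1)[C@@H](OCc1ccccc1)C2 | intermediate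
13 | 6,8-dibromo-penta-O-benzylcatechin | C(c1ccccc1)Oc1c(Br)c(OCc3ccccc3)c2c(c1Br)O[C@H](c1ccc(OCc3ccccc3)c(OCc3ccccc3)c1)[C@@H](OCc1ccccc1)C2 | intermediate
14 | 6-bromo-8-lithio-penta-O-benzylcatechin (drawn regioisomer) | C(c1ccccc1)Oc1c(Br)c(OCc3ccccc3)c2c(c1[Li])O[C@H](c1ccc(OCc3ccccc3)c(OCc3ccccc3)c1)[C@@H](OCc1ccccc1)C2 | intermediate (not isolated)
15 | 6-bromo-8-{hydroxy[(5S)-5-methylcyclopent-1-en-1-yl]methyl}-penta-O-benzylcatechin (carbinol epimers; the 8-bromo-6-carbinol regioisomer is carried along) | C(c1ccccc1)Oc1c(Br)c(OCc3ccccc3)c2c(c1C(O)C4=CCC[C@@H]4C)O[C@H](c1ccc(OCc3ccccc3)c(OCc3ccccc3)c1)[C@@H](OCc1ccccc1)C2 | intermediate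
16 | lithium alkoxide of 6-lithio-8-{hydroxy[(5S)-5-methylcyclopent-1-en-1-yl]methyl}-penta-O-benzylcatechin | C(c1ccccc1)Oc1c([Li])c(OCc3ccccc3)c2c(c1C(O[Li])C4=CCC[C@@H]4C)O[C@H](c1ccc(OCc3ccccc3)c(OCc3ccccc3)c1)[C@@H](OCc1ccccc1)C2 | intermediate (not isolated)
17 | 6,8-bis{hydroxy[(5S)-5-methylcyclopent-1-en-1-yl]methyl}-penta-O-benzylcatechin (carbinol epimers) | C(c1ccccc1)Oc1c(C(O)C4=CCC[C@@H]4C)c(OCc3ccccc3)c2c(c1C(O)C4=CCC[C@@H]4C)O[C@H](c1ccc(OCc3ccccc3)c(OCc3ccccc3)c1)[C@@H](OCc1ccccc1)C2 | intermediate
18 | 6,8-bis{[(5S)-5-methylcyclopent-1-en-1-yl]carbonyl}-penta-O-benzylcatechin | O=C(c1c(OCc3ccccc3)c2c(c(C(=O)C6=CCC[C@@H]6C)c1OCc1ccccc1)O[C@H](c1ccc(OCc3ccccc3)c(OCc3ccccc3)c1)[C@@H](OCc1ccccc1)C2)C4=CCC[C@@H]4C | intermediate (key-step precursor)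
19 | N-methylpropanamide | CCC(=O)NC | starting material
20 | dilithio N-methylpropanamide (C,N-dianion) | CC=C(O[Li])N(C)[Li] | intermediate (not isolated)
21 | tetralithium bis(enolate) bis(amidate) Michael adduct | CN([Li])C(=O)C(C)[C@H]4CC[C@H](C)C4=C(O[Li])c1c(OCc3ccccc3)c2c(c(C(O[Li])=C6[C@@H](C)CC[C@@H]6C(C)C(=O)N(C)[Li])c1OCc1ccccc1)O[C@H](c1ccc(OCc3ccccc3)c(OCc3ccccc3)c1)[C@@H](OCc1ccccc1)C2 | intermediate (not isolated)
22 | 6,8-bis{[(1R,2S,5S)-5-methyl-2-(1-(methylamino)-1-oxopropan-2-yl)cyclopentyl]carbonyl}-penta-O-benzylcatechin (C4 epimers) | CNC(=O)C(C)[C@H]4CC[C@H](C)[C@H]4C(=O)c1c(OCc3ccccc3)c2c(c(C(=O)[C@@H]6[C@@H](C)CC[C@@H]6C(C)C(=O)NC)c1OCc1ccccc1)O[C@H](c1ccc(OCc3ccccc3)c(OCc3ccccc3)c1)[C@@H](OCc1ccccc1)C2 | intermediate (key-step product)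
23 | bis(benzylic carbinol) of 22 (carbinol and C4 epimers) | CNC(=O)C(C)[C@H]4CC[C@H](C)[C@H]4C(O)c1c(OCc3ccccc3)c2c(c(C(O)[C@@H]6[C@@H](C)CC[C@@H]6C(C)C(=O)NC)c1OCc1ccccc1)O[C@H](c1ccc(OCc3ccccc3)c(OCc3ccccc3)c1)[C@@H](OCc1ccccc1)C2 | intermediate
24 | 6,8-bis[(1R,4aS,7S,7aR)-2,4,7-trimethyl-3-oxooctahydro-1H-cyclopenta[c]pyridin-1-yl]-penta-O-benzylcatechin (C4 epimers) | CC1C(=O)N(C)[C@@H](c2c(OCc6ccccc6)c3c(c([C@H]4[C@H]5[C@H](CC[C@@H]5C)C(C)C(=O)N4C)c2OCc2ccccc2)O[C@H](c2ccc(OCc6ccccc6)c(OCc6ccccc6)c2)[C@@H](OCc2ccccc2)C3)[C@H]2[C@@H]1CC[C@@H]2C | intermediate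
25 | 6,8-bis[(1R,4R,4aS,7S,7aR)-2,4,7-trimethyl-3-oxooctahydro-1H-cyclopenta[c]pyridin-1-yl]-penta-O-benzylcatechin | C[C@H]1C(=O)N(C)[C@@H](c2c(OCc6ccccc6)c3c(c([C@H]4[C@H]5[C@H](CC[C@@H]5C)[C@@H](C)C(=O)N4C)c2OCc2ccccc2)O[C@H](c2ccc(OCc6ccccc6)c(OCc6ccccc6)c2)[C@@H](OCc2ccccc2)C3)[C@H]2[C@@H]1CC[C@@H]2C | intermediate
26 | 6,8-bis[(1R,4R,4aR,7S,7aR)-2,4,7-trimethyloctahydro-1H-cyclopenta[c]pyridin-1-yl]-penta-O-benzylcatechin | C[C@H]1CN(C)[C@@H](c2c(OCc6ccccc6)c3c(c([C@H]4[C@H]5[C@H](CC[C@@H]5C)[C@@H](C)CN4C)c2OCc2ccccc2)O[C@H](c2ccc(OCc6ccccc6)c(OCc6ccccc6)c2)[C@@H](OCc2ccccc2)C3)[C@H]2[C@@H]1CC[C@@H]2C | intermediate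
27 | (2R,3S)-2-(3,4-dihydroxyphenyl)-6,8-bis[(1R,4R,4aR,7S,7aR)-2,4,7-trimethyloctahydro-1H-cyclopenta[c]pyridin-1-yl]chromane-3,5,7-triol | C[C@H]1CN(C)[C@@H](c2c(O)c3c(c([C@H]4[C@H]5[C@H](CC[C@@H]5C)[C@@H](C)CN4C)c2O)O[C@H](c2ccc(O)c(O)c2)[C@@H](O)C3)[C@H]2[C@@H]1CC[C@@H]2C | target

**Step count**
Total: 18 steps. Longest linear sequence: 15 steps (1 → 9 in steps 1–6, then steps 10–18). The catechin branch is 12 steps (steps 7–9, then 10–18).

**Steps most likely to fail**

Step 13 (Michael union). The strongly basic dianion may transfer a proton instead of forming the C–C bond (γ-deprotonation of the ring CH2 to a dienolate), the second enone may fail to react, the nucleophile may approach C4a with poor facial selectivity, or the enolate may be protonated at C7a from the wrong face. Fallback: set out from 18 and replace the basic donor by a neutral one in a Mukaiyama–Michael reaction. (E)-1-Methoxy-1-(trimethylsilyloxy)prop-1-ene with catalytic Tf2NH in CH2Cl2 at −78 °C should give the bis(trimethylsilyl enol ether) F1. Cold desilylation with Bu4NF buffered by AcOH protonates C7a under the same kinetic control and should give the bis(δ-keto methyl ester) F2. Aminolysis with Me2AlNHMe (from AlMe3 and MeNH2·HCl, toluene, warm) converts both esters into the N-methylamides and returns to the route at 22.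

Step 15 (lactam closure). The cation may be captured by the amide oxygen instead of nitrogen (an imidate that hydrolyses to a lactone on work-up), it may lose the C7a proton and so scramble the ring fusion, benzyl groups may be lost or migrate in acid, or C1 may not reach equilibrium.

Step 11 (second aryllithium addition). The doubly activated carbinol of 15 may ionise during isolation, the exchange next to the lithium alkoxide may stall, or the aryllithium may be quenched by proton transfer from a benzyloxy CH2 group before it adds. Fallback: set out from 13 and work at the ketone oxidation level, so that no carbinol is handled. Ester 7 is converted with MeNH(OMe)·HCl and i-PrMgCl (THF, −20 → 0 °C) into the Weinreb amide (5S)-N-methoxy-N,5-dimethylcyclopent-1-ene-1-carboxamide F3. Two-fold exchange of 13 with t-BuLi (4.4 equiv, THF, −78 °C) gives the 6,8-dilithio arene F4, which adds to two molecules of F3 to give the chelated bis(tetrahedral adduct) F5. An AcOH quench at −78 °C releases both ketones and returns to the route at 18, bypassing 15, 17 and the oxidation of step 12.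

**Further compounds**
F1 | step 13 | bis(trimethylsilyl enol ether) of the bis(δ-keto methyl ester) | COC(=O)C(C)[C@H]4CC[C@H](C)C4=C(O[Si](C)(C)C)c1c(OCc3ccccc3)c2c(c(C(O[Si](C)(C)C)=C6[C@@H](C)CC[C@@H]6C(C)C(=O)OC)c1OCc1ccccc1)O[C@H](c1ccc(OCc3ccccc3)c(OCc3ccccc3)c1)[C@@H](OCc1ccccc1)C2
F2 | step 13 | 6,8-bis{[(1R,2S,5S)-2-(1-methoxy-1-oxopropan-2-yl)-5-methylcyclopentyl]carbonyl}-penta-O-benzylcatechin | COC(=O)C(C)[C@H]4CC[C@H](C)[C@H]4C(=O)c1c(OCc3ccccc3)c2c(c(C(=O)[C@@H]6[C@@H](C)CC[C@@H]6C(C)C(=O)OC)c1OCc1ccccc1)O[C@H](c1ccc(OCc3ccccc3)c(OCc3ccccc3)c1)[C@@H](OCc1ccccc1)C2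
F3 | step 11 | (5S)-N-methoxy-N,5-dimethylcyclopent-1-ene-1-carboxamide | C[C@H]1CCC=C1C(=O)N(C)OC
F4 | step 11 | 6,8-dilithio-penta-O-benzylcatechin | C(c1ccccc1)Oc1c([Li])c(OCc3ccccc3)c2c(c1[Li])O[C@H](c1ccc(OCc3ccccc3)c(OCc3ccccc3)c1)[C@@H](OCc1ccccc1)C2
F5 | step 11 | dilithium bis(alkoxide) of the 6,8-bis[(N-methoxy-N-methylamino)((5S)-5-methylcyclopent-1-enyl)hydroxymethyl] adduct | C(c1ccccc1)Oc1c(C(O[Li])(N(C)OC)C4=CCC[C@@H]4C)c(OCc3ccccc3)c2c(c1C(O[Li])(N(C)OC)C4=CCC[C@@H]4C)O[C@H](c1ccc(OCc3ccccc3)c(OCc3ccccc3)c1)[C@@H](OCc1ccccc1)C2
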